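**Retrosynthetic overview**
- The target comes from its methyl ester/C2 silyl ether by a late C2 oxidation and an SN2 ester demethylation.
- That bicycle comes from an intramolecular Diels–Alder reaction of an acyclic (E,E)-diene/(E)-enoate tetraene. The C3a–C7a and C4–C5 bonds form together, so the cyclopentane and the cyclohexene are closed in the same step.
- The tetraene comes from a west aldehyde by two formyl-ylide Wittig homologations and a benzylphosphonate olefination; the east enoate comes from ozonolysis/Wittig of a vinyl group.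
- The Me/O/Et stereotriad comes from an anti, Felkin-selective chromium-mediated pentenylation of the aldehyde derived from (S)-Roche ester, the only purchased stereocentre.

Assumption: 1-bromopent-2-ene (sold as a predominantly E mixture), methyl 2-(triphenylphosphoranylidene)butanoate and 2-(triphenylphosphoranylidene)butanal are bought as catalogue reagents.

**Step 1**
Reactants: 1 methyl (S)-3-hydroxy-2-methylpropanoate ((S)-Roche ester); 2 chlorotriethylsilane
Product: 3 methyl (S)-2-methyl-3-(triethylsilyloxy)propanoate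
Conditions: imidazole, CH2Cl2, 0 °C → rt
Reagents that add atoms: chlorotriethylsilane (2), CC[Si](Cl)(CC)CC
Why: Standard silylation of the primary alcohol, which leaves the purchased stereocentre untouched.

**Step 2**
Reactants: 3 methyl (S)-2-methyl-3-(triethylsilyloxy)propanoate
Product: 4 (S)-2-methyl-3-(triethylsilyloxy)propanal
Conditions: i-Bu2AlH (1.1 equiv), CH2Cl2, −78 °C; MeOH, aq. potassium sodium tartrate; used crude
Reagents that add atoms: none
Why: Low-temperature partial ester reduction stops at the aluminium hemiacetal, so the aldehyde is released only on work-up and the α-stereocentre is not epimerised.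

**Step 3**
Reactants: 4 (S)-2-methyl-3-(triethylsilyloxy)propanal; 5 (E)-1-bromopent-2-ene
Product: 6 (2S,3S,4S)-4-ethyl-2-methyl-1-(triethylsilyloxy)hex-5-en-3-ol
Conditions: CrCl2 (3 equiv), 5 (1.5 equiv), THF, 0 °C → rt
Reagents that add atoms: (E)-1-bromopent-2-ene (5), CC/C=C/CBr
Why: Nozaki–Hiyama allylation: the γ-ethylallyl chromium species (trivalent chromium) adds through a chair transition state (OH/Et anti whatever the bromide geometry) to the Felkin–Anh face of the α-methyl aldehyde (OH/Me syn), expected about 4–6:1, with minor isomers removed by chromatography.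

**Step 4**
Reactants: 6 (2S,3S,4S)-4-ethyl-2-methyl-1-(triethylsilyloxy)hex-5-en-3-ol; 7 triethylsilyl trifluoromethanesulfonate
Product: 8 (3S,4S,5S)-3-ethyl-5-methyl-4,6-bis(triethylsilyloxy)hex-1-ene
Conditions: 2,6-lutidine, CH2Cl2, −78 → 0 °C
Reagents that add atoms: triethylsilyl trifluoromethanesulfonate (7), CC[Si](CC)(CC)OS(=O)(=O)C(F)(F)F
Why: The silyl triflate silylates the hindered secondary alcohol, blocking β-elimination and retro-aldol pathways in the aldehyde steps that follow.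

**Step 5**
Reactants: 8 (3S,4S,5S)-3-ethyl-5-methyl-4,6-bis(triethylsilyloxy)hex-1-ene; 9 methyl 2-(triphenylphosphoranylidene)butanoate
Product: 11 methyl (2E,4S,5S,6S)-2,4-diethyl-6-methyl-5,7-bis(triethylsilyloxy)hept-2-enoate, via aldehyde 10 (not isolated)
Conditions: O3, CH2Cl2, −78 °C; PPh3, −78 °C → rt; solvent switch to PhMe, 9 (2.5 equiv), 80 °C
Reagents that add atoms: methyl 2-(triphenylphosphoranylidene)butanoate (9), CCC(C(=O)OC)=P(c1ccccc1)(c1ccccc1)c1ccccc1
Why: Ozonolysis of the only alkene gives the α-chiral aldehyde, which is trapped without isolation by the stabilised ylide (Wittig reaction) under neutral conditions to give the (E)-trisubstituted enoate without epimerisation.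

**Step 6**
Reactants: 11 methyl (2E,4S,5S,6S)-2,4-diethyl-6-methyl-5,7-bis(triethylsilyloxy)hept-2-enoate
Product: 12 methyl (2E,4S,5S,6R)-2,4-diethyl-6-methyl-7-oxo-5-(triethylsilyloxy)hept-2-enoate
Conditions: (COCl)2, DMSO, CH2Cl2, −78 → −30 °C; Et3N, → 0 °C
Reagents that add atoms: none
Why: Under Swern conditions a primary triethylsilyl ether is cleaved and oxidised directly to the aldehyde, while the hindered secondary silyl ether and the enoate are untouched (Swern oxidative desilylation).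

**Step 7**
Reactants: 12 methyl (2E,4S,5S,6R)-2,4-diethyl-6-methyl-7-oxo-5-(triethylsilyloxy)hept-2-enoate; 13 2-(triphenylphosphoranylidene)butanal
Product: 14 methyl (2E,4S,5R,6S,7E)-2,4,8-triethyl-6-methyl-9-oxo-5-(triethylsilyloxy)nona-2,7-dienoate
Conditions: 13 (1.5 equiv), PhMe, 90 °C
Reagents that add atoms: 2-(triphenylphosphoranylidene)butanal (13), CCC(C=O)=P(c1ccccc1)(c1ccccc1)c1ccccc1
Why: Wittig reaction of the formyl-stabilised ylide gives the (E)-2-ethyl enal, and the conjugated product is much less reactive than the starting aldehyde, so the homologation stops after one unit.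

**Step 8**
Reactants: 14 methyl (2E,4S,5R,6S,7E)-2,4,8-triethyl-6-methyl-9-oxo-5-(triethylsilyloxy)nona-2,7-dienoate; 13 2-(triphenylphosphoranylidene)butanal
Product: 15 methyl (2E,4S,5R,6S,7E,9E)-2,4,8,10-tetraethyl-6-methyl-11-oxo-5-(triethylsilyloxy)undeca-2,7,9-trienoate
Conditions: 13 (3 equiv), PhMe, 110 °C, stopped at full conversion of 14
Reagents that add atoms: 2-(triphenylphosphoranylidene)butanal (13), CCC(C=O)=P(c1ccccc1)(c1ccccc1)c1ccccc1
Why: A second Wittig homologation with the same stabilised ylide gives the (E,E)-dienal, whose acceptor-substituted diene is too electron-poor to cyclise onto the enoate at this stage.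

**Step 9**
Reactants: 15 methyl (2E,4S,5R,6S,7E,9E)-2,4,8,10-tetraethyl-6-methyl-11-oxo-5-(triethylsilyloxy)undeca-2,7,9-trienoate; 16 diethyl benzylphosphonate
Product: 18 methyl (1S,2R,3S,3aR,4R,5S,7aR)-3,4,5,7-tetraethyl-1-methyl-5-[(E)-2-phenylethenyl]-2-(triethylsilyloxy)-2,3,3a,4,5,7a-hexahydro-1H-indene-4-carboxylate, via tetraene 17 (not isolated)
Conditions: 16, KN(SiMe3)2, THF, −78 → 0 °C; then AcOH (0.2 equiv), BHT, PhMe, 105 °C
Reagents that add atoms: diethyl benzylphosphonate (16), CCOP(=O)(Cc1ccccc1)OCC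
Why: The Horner–Wadsworth–Emmons reaction gives the (E)-styryl unit, and on heating the (E,E)-diene and (E)-enoate undergo the intramolecular Diels–Alder reaction through the trans-fused, ester-endo transition state in which each tether stereocentre keeps its C–H in the plane of the adjacent trisubstituted alkene (A1,3 strain), so bonding occurs anti to Me and to Et and C3a, C4, C5 and C7a are set from C1 and C3.

**Step 10**
Reactants: 18 methyl (1S,2R,3S,3aR,4R,5S,7aR)-3,4,5,7-tetraethyl-1-methyl-5-[(E)-2-phenylethenyl]-2-(triethylsilyloxy)-2,3,3a,4,5,7a-hexahydro-1H-indene-4-carboxylate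
Product: 20 methyl (1S,3S,3aR,4R,5S,7aR)-3,4,5,7-tetraethyl-1-methyl-2-oxo-5-[(E)-2-phenylethenyl]-2,3,3a,4,5,7a-hexahydro-1H-indene-4-carboxylate, via alcohol 19 (not isolated)
Conditions: CrO3, H2SO4, H2O, acetone, 0 °C → rt
Reagents that add atoms: none
Why: The acidic hexavalent-chromium medium (Jones oxidation) hydrolyses the secondary silyl ether and oxidises the freed alcohol in the same flask, and both α-stereocentres already sit in the thermodynamically preferred all-trans arrangement, so enolisation cannot scramble them.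

**Step 11**
Reactants: 20 methyl (1S,3S,3aR,4R,5S,7aR)-3,4,5,7-tetraethyl-1-methyl-2-oxo-5-[(E)-2-phenylethenyl]-2,3,3a,4,5,7a-hexahydro-1H-indene-4-carboxylate
Product: 21 (1S,3S,3aR,4R,5S,7aR)-3,4,5,7-tetraethyl-1-methyl-2-oxo-5-[(E)-2-phenylethenyl]-2,3,3a,4,5,7a-hexahydro-1H-indene-4-carboxylic acid (target)
Conditions: sodium propane-1-thiolate (NaSCH2CH2CH3), DMF, 60 °C; then 1 M HCl
Reagents that add atoms: none
Why: The ester carbonyl between two fully substituted carbons is too hindered for acyl attack, so the thiolate cleaves it by SN2 attack at the methyl carbon (nucleophilic ester dealkylation) without touching any stereocentre.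

**Compound list**
1 | methyl (S)-3-hydroxy-2-methylpropanoate ((S)-Roche ester) | COC(=O)[C@@H](C)CO | starting material
2 | chlorotriethylsilane | CC[Si](Cl)(CC)CC | starting material
3 | methyl (S)-2-methyl-3-(triethylsilyloxy)propanoate | CC[Si](CC)(CC)OC[C@H](C)C(=O)OC | intermediate
4 | (S)-2-methyl-3-(triethylsilyloxy)propanal | CC[Si](CC)(CC)OC[C@H](C)C=O | intermediate
5 | (E)-1-bromopent-2-ene | CC/C=C/CBr | starting material
6 | (2S,3S,4S)-4-ethyl-2-methyl-1-(triethylsilyloxy)hex-5-en-3-ol | CC[Si](CC)(CC)OC[C@H](C)[C@@H](O)[C@H](C=C)CC | intermediate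
7 | triethylsilyl trifluoromethanesulfonate | CC[Si](CC)(CC)OS(=O)(=O)C(F)(F)F | starting material
8 | (3S,4S,5S)-3-ethyl-5-methyl-4,6-bis(triethylsilyloxy)hex-1-ene | CC[Si](CC)(CC)OC[C@H](C)[C@@H](O[Si](CC)(CC)CC)[C@H](C=C)CC | intermediate
9 | methyl 2-(triphenylphosphoranylidene)butanoate | CCC(C(=O)OC)=P(c1ccccc1)(c1ccccc1)c1ccccc1 | starting material
10 | (2R,3R,4S)-2-ethyl-4-methyl-3,5-bis(triethylsilyloxy)pentanal | CC[Si](CC)(CC)OC[C@H](C)[C@@H](O[Si](CC)(CC)CC)[C@H](C=O)CC | intermediate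
11 | methyl (2E,4S,5S,6S)-2,4-diethyl-6-methyl-5,7-bis(triethylsilyloxy)hept-2-enoate | CC[Si](CC)(CC)OC[C@H](C)[C@@H](O[Si](CC)(CC)CC)[C@H](/C=C(\CC)C(=O)OC)CC | intermediate
12 | methyl (2E,4S,5S,6R)-2,4-diethyl-6-methyl-7-oxo-5-(triethylsilyloxy)hept-2-enoate | O=C[C@H](C)[C@@H](O[Si](CC)(CC)CC)[C@H](/C=C(\CC)C(=O)OC)CC | intermediate
13 | 2-(triphenylphosphoranylidene)butanal | CCC(C=O)=P(c1ccccc1)(c1ccccc1)c1ccccc1 | starting material
14 | methyl (2E,4S,5R,6S,7E)-2,4,8-triethyl-6-methyl-9-oxo-5-(triethylsilyloxy)nona-2,7-dienoate | O=C/C(CC)=C/[C@H](C)[C@@H](O[Si](CC)(CC)CC)[C@H](/C=C(\CC)C(=O)OC)CC | intermediate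
15 | methyl (2E,4S,5R,6S,7E,9E)-2,4,8,10-tetraethyl-6-methyl-11-oxo-5-(triethylsilyloxy)undeca-2,7,9-trienoate | O=C/C(CC)=C/C(CC)=C/[C@H](C)[C@@H](O[Si](CC)(CC)CC)[C@H](/C=C(\CC)C(=O)OC)CC | intermediate
16 | diethyl benzylphosphonate | CCOP(=O)(Cc1ccccc1)OCC | starting material
17 | methyl (2E,4S,5R,6S,7E,9E,11E)-2,4,8,10-tetraethyl-6-methyl-12-phenyl-5-(triethylsilyloxy)dodeca-2,7,9,11-tetraenoate | c1ccccc1/C=C/C(CC)=C/C(CC)=C/[C@H](C)[C@@H](O[Si](CC)(CC)CC)[C@H](/C=C(\CC)C(=O)OC)CC | intermediate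
18 | methyl (1S,2R,3S,3aR,4R,5S,7aR)-3,4,5,7-tetraethyl-1-methyl-5-[(E)-2-phenylethenyl]-2-(triethylsilyloxy)-2,3,3a,4,5,7a-hexahydro-1H-indene-4-carboxylate | CCC1=C[C@@](/C=C/c2ccccc2)(CC)[C@](CC)(C(=O)OC)[C@@H]2[C@@H]1[C@H](C)[C@@H](O[Si](CC)(CC)CC)[C@H]2CC | intermediate
19 | methyl (1S,2R,3S,3aR,4R,5S,7aR)-3,4,5,7-tetraethyl-2-hydroxy-1-methyl-5-[(E)-2-phenylethenyl]-2,3,3a,4,5,7a-hexahydro-1H-indene-4-carboxylate | CCC1=C[C@@](/C=C/c2ccccc2)(CC)[C@](CC)(C(=O)OC)[C@@H]2[C@@H]1[C@H](C)[C@@H](O)[C@H]2CC | intermediate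
20 | methyl (1S,3S,3aR,4R,5S,7aR)-3,4,5,7-tetraethyl-1-methyl-2-oxo-5-[(E)-2-phenylethenyl]-2,3,3a,4,5,7a-hexahydro-1H-indene-4-carboxylate | CCC1=C[C@@](/C=C/c2ccccc2)(CC)[C@](CC)(C(=O)OC)[C@@H]2[C@@H]1[C@H](C)C(=O)[C@H]2CC | intermediate
21 | (1S,3S,3aR,4R,5S,7aR)-3,4,5,7-tetraethyl-1-methyl-2-oxo-5-[(E)-2-phenylethenyl]-2,3,3a,4,5,7a-hexahydro-1H-indene-4-carboxylic acid | CCC1=C[C@@](/C=C/c2ccccc2)(CC)[C@](CC)(C(=O)O)[C@@H]2[C@@H]1[C@H](C)C(=O)[C@H]2CC | target

**Totals**
Total step count: 11 (steps 5, 9 and 10 each run two operations in one flask).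
Longest linear sequence: 11 steps from (S)-Roche ester 1; all other inputs are purchased.

**Three steps most likely to fail, with fallbacks**

Step 9 (olefination/intramolecular Diels–Alder). The risk is that the bond between two fully substituted carbons forms slowly, or that the cis-fused adduct competes. The fallback sets out from 15: run only the olefination (16, KN(SiMe3)2, THF, −78 → 0 °C) and isolate tetraene 17 cold. HF·pyridine in THF/pyridine then gives methyl (2E,4S,5R,6S,7E,9E,11E)-2,4,8,10-tetraethyl-5-hydroxy-6-methyl-12-phenyldodeca-2,7,9,11-tetraenoate F3. Dess–Martin periodinane with NaHCO3 gives methyl (2E,4S,6S,7E,9E,11E)-2,4,8,10-tetraethyl-6-methyl-5-oxo-12-phenyldodeca-2,7,9,11-tetraenoate F4. Its flatter keto tether should cyclise under milder conditions (rt to 40 °C, or Me2AlCl at −40 °C), still anti to Me and Et, directly to 20, where it rejoins the route before step 11.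

Step 3 (facial selectivity of the chromium allylation). The risk is an inseparable or low Felkin:anti-Felkin ratio. The fallback sets out from 4 and uses an anti-selective boron aldol instead. The E-enol borinate of S-tert-butyl butanethioate ((c-C6H11)2BCl, Et3N, Et2O, −78 → 0 °C) adds to 4 with strong Felkin preference to give S-tert-butyl (2R,3R,4S)-2-ethyl-3-hydroxy-4-methyl-5-(triethylsilyloxy)pentanethioate F1. Silylation (7, 2,6-lutidine) gives S-tert-butyl (2R,3R,4S)-2-ethyl-4-methyl-3,5-bis(triethylsilyloxy)pentanethioate F2. Reduction with i-Bu2AlH at −78 °C gives aldehyde 10, which rejoins the route at the Wittig stage of step 5.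

Step 11 (cleavage of the very hindered ester). The risk is incomplete demethylation. The fallback sets out from 18 and replaces dealkylation by a reduction/oxidation sequence. LiAlH4 in THF (0 °C → reflux) reduces the ester to [(1S,2R,3S,3aR,4R,5S,7aR)-3,4,5,7-tetraethyl-1-methyl-5-[(E)-2-phenylethenyl]-2-(triethylsilyloxy)-2,3,3a,4,5,7a-hexahydro-1H-inden-4-yl]methanol F5. CrO3/H2SO4 in aqueous acetone then oxidises the primary alcohol to the acid and, after desilylation in the same flask, the secondary alcohol to the ketone, arriving directly at 21.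

**Further compounds**
F1 | step 3 | S-tert-butyl (2R,3R,4S)-2-ethyl-3-hydroxy-4-methyl-5-(triethylsilyloxy)pentanethioate | CC[Si](CC)(CC)OC[C@H](C)[C@@H](O)[C@H](C(=O)SC(C)(C)C)CC
F2 | step 3 | S-tert-butyl (2R,3R,4S)-2-ethyl-4-methyl-3,5-bis(triethylsilyloxy)pentanethioate | CC[Si](CC)(CC)OC[C@H](C)[C@@H](O[Si](CC)(CC)CC)[C@H](C(=O)SC(C)(C)C)CC
F3 | step 9 | methyl (2E,4S,5R,6S,7E,9E,11E)-2,4,8,10-tetraethyl-5-hydroxy-6-methyl-12-phenyldodeca-2,7,9,11-tetraenoate | c1ccccc1/C=C/C(CC)=C/C(CC)=C/[C@H](C)[C@@H](O)[C@H](/C=C(\CC)C(=O)OC)CC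
F4 | step 9 | methyl (2E,4S,6S,7E,9E,11E)-2,4,8,10-tetraethyl-6-methyl-5-oxo-12-phenyldodeca-2,7,9,11-tetraenoate | c1ccccc1/C=C/C(CC)=C/C(CC)=C/[C@H](C)C(=O)[C@H](/C=C(\CC)C(=O)OC)CC
F5 | step 11 | [(1S,2R,3S,3aR,4R,5S,7aR)-3,4,5,7-tetraethyl-1-methyl-5-[(E)-2-phenylethenyl]-2-(triethylsilyloxy)-2,3,3a,4,5,7a-hexahydro-1H-inden-4-yl]methanol | CCC1=C[C@@](/C=C/c2ccccc2)(CC)[C@](CC)(CO)[C@@H]2[C@@H]1[C@H](C)[C@@H](O[Si](CC)(CC)CC)[C@H]2CC
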